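Ring A of pebrellin bears oxygen on every carbon from C5 to C8a. C5, C7 and C8a mark the alternating carbonyls of a polyketide chain, C6 and C8 carry two additional alpha-oxygens, and O1, C2, C3 and C4 can be stored beforehand in the ring C pyranone. Everything rests on cutting C5–C6. The precursor is a 6-aryl-4-pyranone with a methyl ester on pyranone C3 (future C5) and a 3-benzyloxy-1-methoxy-2-oxopropyl chain on pyranone C2 (future C8, C7, C6). Twofold deprotonation lets the chain terminus attack the ester, so one operation closes and aromatizes ring A and delivers O6 as benzyl ether, O8 as methyl ether, and O5 and O7 as phenols of different acidity.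

Key step: step 5

Remark on the chemistry: the target has no stereocentre. Compound 9 is racemic at its methoxymethine carbon and is drawn as the keto tautomer, although it should be largely enolised; this centre disappears in step 5. Labels O1 to C8a follow flavone numbering, and "pyranone C2/C3" refers to the monocyclic ring.

Step 1
Reactants: 1 3-(3,4-dimethoxyphenyl)propiolic acid
Product: 2 3-(3,4-dimethoxyphenyl)propioloyl chloride
Conditions: (COCl)2 (1.3 equiv), DMF (cat.), CH2Cl2, 0 °C to rt; concentrate, use crude
Reagents that add atoms: oxalyl chloride, O=C(Cl)C(=O)Cl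
Why: DMF-catalysed acid chloride formation (Vilsmeier-type activation) runs at or below room temperature, which should spare the alkyne and the aryl methyl ethers and avoid the thermal self-condensation known for arylpropiolic acids.

Step 2
Reactants: 2 3-(3,4-dimethoxyphenyl)propioloyl chloride; 3 methyl 4-methoxyacetoacetate
Product: 5 methyl 6-(3,4-dimethoxyphenyl)-2-(methoxymethyl)-4-oxo-4H-pyran-3-carboxylate, via alkynoyl keto ester 4 (not isolated)
Conditions: MgCl2 (1.1 equiv), pyridine (2.2 equiv), CH2Cl2, 0 °C, then 2, 0 °C to rt; DMAP (0.1 equiv), rt; 1 M HCl wash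
Reagents that add atoms: none
Why: A magnesium-chelate C-acylation of the beta-keto ester (MgCl2/pyridine soft enolisation) places the alkynoyl group on C2, and the ketone enol oxygen of 4 then adds to the ynone beta-carbon in a 6-endo-dig oxa-Michael closure, kept away from the 5-exo mode by nucleophilic DMAP catalysis, which is the classical alkynoyl chloride entry to 4-pyranone-3-carboxylates; no stereocentre results.

Step 3
Reactants: 6 benzyloxyacetyl chloride
Product: 7 2-(benzyloxy)-N-methoxy-N-methylacetamide
Conditions: MeNH(OMe)·HCl (1.1 equiv), Et3N (2.3 equiv), CH2Cl2, 0 °C to rt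
Reagents that add atoms: N,O-dimethylhydroxylamine hydrochloride, CNOC.Cl
Why: Plain N-acylation of the hydroxylamine by the acid chloride (Weinreb amide formation) is fast at 0 °C and does not touch the benzyl ether.

Step 4
Reactants: 5 methyl 6-(3,4-dimethoxyphenyl)-2-(methoxymethyl)-4-oxo-4H-pyran-3-carboxylate; 7 2-(benzyloxy)-N-methoxy-N-methylacetamide
Product: 9 methyl 2-[3-(benzyloxy)-1-methoxy-2-oxopropyl]-6-(3,4-dimethoxyphenyl)-4-oxo-4H-pyran-3-carboxylate (racemic), via lithium hemiaminal adduct 8 (not isolated)
Conditions: LiN(iPr)2 (LDA, 1.1 equiv), THF, −78 °C; 7 (1.2 equiv), −78 to −20 °C; cold 1 M HCl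
Reagents that add atoms: none
Why: The methoxymethyl CH2 is vinylogously acidified by C4=O and by the 3-ester, so the amide base gives the exocyclic dienolate, which reacts at its gamma-carbon (attack at pyranone C3 would break the pyranone conjugation) in a Weinreb ketone synthesis whose chelated adduct 8, and whose basic leaving group if 8 collapses early, should suppress the double acylation, O-acylation, ketene formation and proton-transfer losses expected from an acid chloride; the new methoxymethine centre forms racemic and is erased in step 5.

Step 5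
Reactants: 9 methyl 2-[3-(benzyloxy)-1-methoxy-2-oxopropyl]-6-(3,4-dimethoxyphenyl)-4-oxo-4H-pyran-3-carboxylate (racemic)
Product: 11 6-(benzyloxy)-5,7-dihydroxy-8-methoxy-2-(3,4-dimethoxyphenyl)-4H-chromen-4-one, via dienone tautomer 10 (not isolated)
Conditions: LiN(iPr)2 (LDA, 3.3 equiv), THF, −78 °C, 9 added to the base; warm to rt; 1 M HCl
Reagents that add atoms: none
Why: The first equivalent of base removes the methoxymethine proton (future C8) and the second a benzyloxymethylene proton (future C6); the terminal carbon of this dianion adds to the ester carbonyl (future C5), methoxide leaves, and dienone 10 gives up its C6 proton to become the aromatic 5,7-diphenoxide, which makes the sequence irreversible. The closest known reaction type is the Dieckmann (intramolecular Claisen) cyclisation of 1,3-dicarbonyl dianions and poly-beta-carbonyl esters to phloroglucinols and 1,3-naphthalenediols. Ring A closes in the 6-(enolendo)-exo-trig mode, and with O1, C2, C3 and C4 already tied up in ring C the chain can fold in one way only. No stereocentre is created, since the racemic centre of 9 becomes sp2. The step needs acylation at C6 and not at O7: lithium bridging O7 and the C8 methoxy oxygen turns O7 away from the ester and C6 toward it, the terminal carbanion is the most nucleophilic site, and any lactone formed can be reopened by the liberated LiOMe whereas the C-acylated material is drained by aromatisation. The ester, squeezed between C4=O and the branched substituent on pyranone C2, is twisted out of the ring plane, so the first negative charge (mainly on O4 and O7) should deactivate it little while its pi* orbital faces C6, and adding 9 to excess base keeps the lifetime of the monoanion short.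

Step 6
Reactants: 11 6-(benzyloxy)-5,7-dihydroxy-8-methoxy-2-(3,4-dimethoxyphenyl)-4H-chromen-4-one
Product: 12 6-(benzyloxy)-5-hydroxy-7,8-dimethoxy-2-(3,4-dimethoxyphenyl)-4H-chromen-4-one
Conditions: MeI (1.05 equiv), K2CO3 (1.1 equiv), acetone, rt
Reagents that add atoms: iodomethane, CI
Why: Williamson-type O-methylation with about one equivalent of weak base selects by acidity, since the 7-OH is a vinylogous acid conjugated with C4=O whereas the 5-OH is held in a hydrogen bond to C4=O, and C-methylation is impossible on the fully substituted ring A.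

Step 7
Reactants: 12 6-(benzyloxy)-5-hydroxy-7,8-dimethoxy-2-(3,4-dimethoxyphenyl)-4H-chromen-4-one
Product: 13 pebrellin, 5,6-dihydroxy-7,8-dimethoxy-2-(3,4-dimethoxyphenyl)-4H-chromen-4-one
Conditions: H2 (1 atm), Pd/C (10 wt% Pd), EtOAc–MeOH, rt
Reagents that add atoms: none
Why: Catalytic hydrogenolysis cleaves only the benzylic C–O bond, the flavone C2–C3 double bond and the four methyl ethers being inert at 1 atm and room temperature, and the neutral medium should avoid both Wessely–Moser isomerisation and oxidation of the 5,6-diol.

Compound list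
1 | 3-(3,4-dimethoxyphenyl)propiolic acid | COc1ccc(C#CC(=O)O)cc1OC | starting material
2 | 3-(3,4-dimethoxyphenyl)propioloyl chloride | COc1ccc(C#CC(=O)Cl)cc1OC | intermediate
3 | methyl 4-methoxyacetoacetate | COCC(=O)CC(=O)OC | starting material
4 | methyl 2-[3-(3,4-dimethoxyphenyl)prop-2-ynoyl]-4-methoxy-3-oxobutanoate (enolised, configurationally labile, present as magnesium chelate) | COCC(=O)C(C(=O)OC)C(=O)C#Cc1ccc(OC)c(OC)c1 | intermediate
5 | methyl 6-(3,4-dimethoxyphenyl)-2-(methoxymethyl)-4-oxo-4H-pyran-3-carboxylate | COCc1oc(-c2ccc(OC)c(OC)c2)cc(=O)c1C(=O)OC | intermediate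
6 | benzyloxyacetyl chloride | O=C(Cl)COCc1ccccc1 | starting material
7 | 2-(benzyloxy)-N-methoxy-N-methylacetamide | CON(C)C(=O)COCc1ccccc1 | intermediate
8 | lithium alkoxide of methyl 2-{3-(benzyloxy)-2-hydroxy-1-methoxy-2-[methoxy(methyl)amino]propyl}-6-(3,4-dimethoxyphenyl)-4-oxo-4H-pyran-3-carboxylate (racemic mixture of diastereomers) | COC(=O)c1c(C(OC)C([O-])(COCc2ccccc2)N(C)OC)oc(-c2ccc(OC)c(OC)c2)cc1=O.[Li+] | intermediate
9 | methyl 2-[3-(benzyloxy)-1-methoxy-2-oxopropyl]-6-(3,4-dimethoxyphenyl)-4-oxo-4H-pyran-3-carboxylate (racemic) | COC(=O)c1c(C(OC)C(=O)COCc2ccccc2)oc(-c2ccc(OC)c(OC)c2)cc1=O | intermediate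
10 | 6-(benzyloxy)-7-hydroxy-8-methoxy-2-(3,4-dimethoxyphenyl)-4H-chromene-4,5(6H)-dione (racemic, present as lithium enolate) | COc1ccc(cc1OC)C1=CC(=O)C2=C(O1)C(OC)=C(O)C(OCc1ccccc1)C2=O | intermediate
11 | 6-(benzyloxy)-5,7-dihydroxy-8-methoxy-2-(3,4-dimethoxyphenyl)-4H-chromen-4-one | COc1ccc(-c2cc(=O)c3c(O)c(OCc4ccccc4)c(O)c(OC)c3o2)cc1OC | intermediate
12 | 6-(benzyloxy)-5-hydroxy-7,8-dimethoxy-2-(3,4-dimethoxyphenyl)-4H-chromen-4-one | COc1ccc(-c2cc(=O)c3c(O)c(OCc4ccccc4)c(OC)c(OC)c3o2)cc1OC | intermediate
13 | pebrellin, 5,6-dihydroxy-7,8-dimethoxy-2-(3,4-dimethoxyphenyl)-4H-chromen-4-one | COc1ccc(-c2cc(=O)c3c(O)c(O)c(OC)c(OC)c3o2)cc1OC | target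

Total step count: 7
Longest linear sequence: 6 steps (1 → 2 → 5 → 9 → 11 → 12 → 13, that is steps 1, 2, 4, 5, 6 and 7)

Steps most likely to fail

1. Step 5.
- **What may go wrong:** acyl transfer to the enolate oxygen O7 in place of C6, a closure that stalls because the anionic pyranone repels the carbanion, or base-induced opening of ring C.
- **Fallback, from 9 back to 11:** the oxygen is allowed to react first, and the acyl group is then moved to carbon under equilibrating conditions. Heating 9 with DBU in toluene should expel methanol and give the enol lactone 7-[(benzyloxy)methyl]-2-(3,4-dimethoxyphenyl)-8-methoxy-4H,5H-pyrano[4,3-b]pyran-4,5-dione F1. Mg(OMe)2 in refluxing MeOH should then reopen the lactone and, with magnesium as template, shift the acyl carbon from O7 to C6. This is the classical alkoxide rearrangement of an enol lactone into a cyclic 1,3-dione, as in benzylidenephthalide to 2-phenylindane-1,3-dione or triketo-acid pyranones to acylphloroglucinols. Aromatisation to 11 acts as the sink.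

2. Step 4.
- **What may go wrong:** sluggish addition of the strongly stabilised carbanion to the amide, return of 5 by proton transfer, or self-condensation of the anion with the ester of a second molecule.
- **Fallback, from 3 and 7 back to 9:** the chain is lengthened before the pyranone is built. The 1,3-dianion of 3 (NaH, then n-BuLi, THF, 0 °C) is a far more reactive nucleophile. It is acylated at its gamma-carbon by 7 to give methyl 6-(benzyloxy)-4-methoxy-3,5-dioxohexanoate F2. MgCl2/pyridine C-acylation of F2 at C2 with 2 should give methyl 6-(benzyloxy)-2-[3-(3,4-dimethoxyphenyl)prop-2-ynoyl]-4-methoxy-3,5-dioxohexanoate F3. Its C3 enol oxygen closes onto the ynone as in step 2 and gives 9. Acylation at C4 of F2 would build a non-enolisable quaternary tricarbonyl that reverts readily, so the C2 product should accumulate.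

3. Step 2.
- **What may go wrong:** conjugate addition of chloride or pyridine to the alkynoyl chloride, O-acylation of the enolate, or closure in the 5-exo mode.
- **Fallback, from 3 back to 5:** the alkyne is replaced by an alkene and the oxidation level is restored afterwards, following the chalcone–flavanone–flavone logic. Commercial (E)-3,4-dimethoxycinnamoyl chloride C-acylates 3 under the same MgCl2/pyridine conditions to give methyl 2-[(E)-3-(3,4-dimethoxyphenyl)acryloyl]-4-methoxy-3-oxobutanoate F4. A catalytic amount of piperidine should close it by 6-endo-trig oxa-Michael addition to methyl 6-(3,4-dimethoxyphenyl)-2-(methoxymethyl)-4-oxo-5,6-dihydro-4H-pyran-3-carboxylate F5. DDQ in dioxane then removes the electron-rich benzylic hydride and gives 5.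

Further compounds
F1 | step 5 | 7-[(benzyloxy)methyl]-2-(3,4-dimethoxyphenyl)-8-methoxy-4H,5H-pyrano[4,3-b]pyran-4,5-dione | COc1ccc(cc1OC)C1=CC(=O)C2=C(O1)C(OC)=C(COCc1ccccc1)OC2=O
F2 | step 4 | methyl 6-(benzyloxy)-4-methoxy-3,5-dioxohexanoate (racemic, labile) | COC(=O)CC(=O)C(OC)C(=O)COCc1ccccc1
F3 | step 4 | methyl 6-(benzyloxy)-2-[3-(3,4-dimethoxyphenyl)prop-2-ynoyl]-4-methoxy-3,5-dioxohexanoate (enolised, configurationally labile) | COC(=O)C(C(=O)C#Cc1ccc(OC)c(OC)c1)C(=O)C(OC)C(=O)COCc1ccccc1
F4 | step 2 | methyl 2-[(E)-3-(3,4-dimethoxyphenyl)acryloyl]-4-methoxy-3-oxobutanoate (enolised, configurationally labile at C2) | COCC(=O)C(C(=O)OC)C(=O)/C=C/c1ccc(OC)c(OC)c1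
F5 | step 2 | methyl 6-(3,4-dimethoxyphenyl)-2-(methoxymethyl)-4-oxo-5,6-dihydro-4H-pyran-3-carboxylate (racemic) | COCC1=C(C(=O)OC)C(=O)CC(O1)c1ccc(OC)c(OC)c1
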